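Retrosynthetic overview
1. The plan rests on ring A, the benzo ring of the chromone. Heptyl-bearing C5 and C4a (which carries acyl carbon C4) are adjacent, and C4a has oxygenated C8a on its other side, which is the pattern left by carbometallation and capture of a 3-alkoxyaryne.
2. Last disconnections: the ring C acid comes from its methyl ester by O–CH3 cleavage. Ring B (the pyranone, the only ring built) comes from O1–C2 closure by the C8a phenol after demethylation.
3. Key disconnection: C5–heptyl and C4a–C4 are cut together. This leads back to 1-fluoro-3,5-dimethoxybenzene (ring A), heptyllithium, and a ring C Weinreb amide that holds C4, C3, C2 (masked as its enol methyl ether) and the CH2 link.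
4. The Weinreb amide comes from methyl 2,4-dimethoxy-6-methylbenzoate (ring C). Lateral lithiation/CO2 brings in C2, Meldrum's acid with N,O-dimethylhydroxylamine brings in C3 and C4, and enol methylation follows.
5. Ring order: rings A and C are bought as arenes, and ring B is closed in step 7.

Key step: step 6

Remark: the target has no stereocentre. The only stereo-element on the way is the C2=C3 enol ether geometry, which is erased when ring B forms, so the thermodynamic E isomer is drawn. Chromone numbering is used for the target atoms at every stage.

Step 1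
Reactants: 1 methyl 2,4-dimethoxy-6-methylbenzoate
Product: 3 2-[3,5-dimethoxy-2-(methoxycarbonyl)phenyl]acetic acid, via benzylic lithium compound 2 (not isolated)
Conditions: LiN(iPr)2 (1.2 equiv), THF, −78 °C (1 added to the base); dry CO2 (excess), −78 → 0 °C; 1 M HCl
Reagents that add atoms: carbon dioxide, O=C=O
Why: Lateral lithiation of an ortho-toluate, whose benzylic anion is stabilised by the flanking ester, followed by carboxylation should give the homophthalic half-ester with the aliphatic acid free and the hindered aromatic ester untouched, while inverse addition at −78 °C suppresses self-condensation.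

Step 2
Reactants: 3 2-[3,5-dimethoxy-2-(methoxycarbonyl)phenyl]acetic acid; 4 Meldrum's acid (2,2-dimethyl-1,3-dioxane-4,6-dione)
Product: 5 methyl 2-[2-(2,2-dimethyl-4,6-dioxo-1,3-dioxan-5-ylidene)-2-hydroxyethyl]-4,6-dimethoxybenzoate (acyl Meldrum's acid, enol form)
Conditions: DCC, DMAP, CH2Cl2, 0 °C → rt; filtration, cold aq. KHSO4 wash
Reagents that add atoms: none
Why: Carbodiimide/DMAP C-acylation of Meldrum's acid (Yonemitsu-type chain extension) is routine for arylacetic acids and brings in C3 and C4 without touching the aromatic ester.

Step 3
Reactants: 5 acyl Meldrum's acid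
Product: 7 methyl 2,4-dimethoxy-6-{4-[methoxy(methyl)amino]-2,4-dioxobutyl}benzoate, via acylketene 6 (not isolated)
Conditions: MeNHOMe·HCl, Et3N, toluene, 80 °C
Reagents that add atoms: N,O-dimethylhydroxylamine hydrochloride, CNOC.Cl
Why: Thermal cycloreversion of the acyl Meldrum's acid releases acetone and CO2, and the resulting acylketene is trapped by the hydroxylamine nitrogen, so the β-keto Weinreb amide forms directly and no ester-to-amide exchange beside the ring C ester is needed.

Step 4
Reactants: 7 β-keto Weinreb amide
Product: 8 methyl 2-[(E)-2-methoxy-4-[methoxy(methyl)amino]-4-oxobut-2-enyl]-4,6-dimethoxybenzoate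
Conditions: HC(OMe)3, MeOH, H2SO4 (cat.), rt → 45 °C; solid NaHCO3
Reagents that add atoms: trimethyl orthoformate, COC(OC)OC
Why: Acid-catalysed enol etherification of a β-dicarbonyl compound with an orthoester is run under equilibrating conditions, so it should give the push–pull conjugated E enol ether (methoxy anti to the amide carbonyl) rather than the styrene-type isomer, and it removes the acidic C3 methylene that would quench an organometallic reagent.

Step 5
Reactants: 9 1-bromoheptane
Product: 10 heptyllithium (ether solution, filtered and titrated)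
Conditions: Li (2.3 equiv, about 1% Na), Et2O, −15 → 0 °C, argon
Reagents that add atoms: lithium metal, [Li]
Why: Reductive lithiation of a primary alkyl bromide with lithium metal in cold ether is the classical preparation of n-alkyllithiums, slow cold addition limits Wurtz coupling, and titration allows the exact stoichiometry needed in step 6.

Step 6
Reactants: 11 1-fluoro-3,5-dimethoxybenzene; 10 heptyllithium; 8 methyl 2-[(E)-2-methoxy-4-[methoxy(methyl)amino]-4-oxobut-2-enyl]-4,6-dimethoxybenzoate
Product: 16 methyl 2-[(E)-4-(2-heptyl-4,6-dimethoxyphenyl)-2-methoxy-4-oxobut-2-enyl]-4,6-dimethoxybenzoate, via 2-fluoro-4,6-dimethoxyphenyllithium 12 (not isolated), via 3,5-dimethoxybenzyne 13 (not isolated), via 2-heptyl-4,6-dimethoxyphenyllithium 14 (not isolated), via arylcerium dichloride 15 (not isolated)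
Conditions: 11 (1.6 equiv), 10 (3.1 equiv), THF–Et2O, −78 °C, 1 h, then → −10 °C; recool to −78 °C, anhydrous CeCl3 (1.7 equiv, THF slurry), 1 h; 8 (1.0 equiv) in THF, −78 → −30 °C; cold 0.5 M HCl
Reagents that add atoms: none
Why: The first equivalent of heptyllithium removes the proton flanked by fluorine and methoxy, the most acidic position of 11 and one that occurs twice by symmetry, and on warming 12 loses LiF to give aryne 13. The second equivalent adds to the aryne carbon remote from the neighbouring methoxy group, because this puts the new carbanion beside the inductively withdrawing, lithium-coordinating oxygen, so in 14 heptyl sits on the future C5 and the metal on the future C4a. This is the known tandem addition of organolithium or Grignard reagents to 3-alkoxyarynes with electrophilic capture, finished here by a Weinreb ketone synthesis that forms C4a–C4. Because the CH2 group of 8 is both benzylic and vinylogously activated, 14 is first converted into the much less basic, strongly oxophilic arylcerium 15, which should favour 1,2-addition over proton transfer and over conjugate displacement of the enol methoxy group. Chemoselectivity rests on three points: the chelated N-methoxy adduct cannot collapse before the quench, the di-ortho-substituted electron-rich methyl benzoate of ring C is inert at −78 °C, and 11 is kept in slight excess over half the heptyllithium so that no alkyllithium remains to consume 8. No ring is closed and no stereocentre is created, and the E enol ether is carried through unchanged (partial hydrolysis to the diketone in the quench would be harmless for step 7).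

Step 7
Reactants: 16 methyl 2-[(E)-4-(2-heptyl-4,6-dimethoxyphenyl)-2-methoxy-4-oxobut-2-enyl]-4,6-dimethoxybenzoate
Product: 18 methyl 2-[(5-heptyl-7-hydroxy-4-oxo-4H-chromen-2-yl)methyl]-4,6-dihydroxybenzoate, via tetrahydroxy 1,3-diketone 17 (not isolated)
Conditions: BBr3 (10 equiv), CH2Cl2, −78 °C → rt; ice-water; then HCl (cat.), MeOH, 50 °C
Reagents that add atoms: none
Why: BBr3 ether cleavage removes the four aryl methyl groups and the vinylogous-ester methyl group while the chelated, di-ortho-substituted methyl ester is the slowest site, and acid-catalysed cyclodehydration of the 1-(2-hydroxyaryl)-1,3-diketone (the closing stage of a Baker–Venkataraman-type chromone synthesis: 6-exo-trig attack of the C8a hydroxyl on the C2 carbonyl, then loss of water) forms ring B, with methanol as solvent disfavouring lactonisation onto the ring C ester.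

Step 8
Reactants: 18 methyl 2-[(5-heptyl-7-hydroxy-4-oxo-4H-chromen-2-yl)methyl]-4,6-dihydroxybenzoate
Product: 19 siphulin, 2-[(5-heptyl-7-hydroxy-4-oxo-4H-chromen-2-yl)methyl]-4,6-dihydroxybenzoic acid
Conditions: AlBr3 (8 equiv), tetrahydrothiophene, CH2Cl2, 0 °C → rt; ice-water, dilute HCl to pH 2, kept cold
Reagents that add atoms: none
Why: In this hard-acid/soft-nucleophile ester dealkylation AlBr3 activates the chelated ester and the sulfide attacks the methyl carbon by SN2, so shielding of the acyl carbon does not matter, no hydroxide that would open ring B is present, and the low temperature avoids decarboxylation of the 2,4-dihydroxybenzoic acid, which is why saponification is not used.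

Compound list
1 | methyl 2,4-dimethoxy-6-methylbenzoate | COC(=O)c1c(C)cc(OC)cc1OC | starting material
2 | [3,5-dimethoxy-2-(methoxycarbonyl)benzyl]lithium | [Li]Cc1cc(OC)cc(OC)c1C(=O)OC | intermediate (not isolated)
3 | 2-[3,5-dimethoxy-2-(methoxycarbonyl)phenyl]acetic acid | OC(=O)Cc1cc(OC)cc(OC)c1C(=O)OC | intermediate
4 | Meldrum's acid (2,2-dimethyl-1,3-dioxane-4,6-dione) | CC1(C)OC(=O)CC(=O)O1 | starting material
5 | methyl 2-[2-(2,2-dimethyl-4,6-dioxo-1,3-dioxan-5-ylidene)-2-hydroxyethyl]-4,6-dimethoxybenzoate | COC(=O)c1c(OC)cc(OC)cc1CC(O)=C1C(=O)OC(C)(C)OC1=O | intermediate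
6 | methyl 2-(2,4-dioxobut-3-enyl)-4,6-dimethoxybenzoate (acylketene) | COC(=O)c1c(OC)cc(OC)cc1CC(=O)C=C=O | intermediate (not isolated)
7 | methyl 2,4-dimethoxy-6-{4-[methoxy(methyl)amino]-2,4-dioxobutyl}benzoate | CON(C)C(=O)CC(=O)Cc1cc(OC)cc(OC)c1C(=O)OC | intermediate
8 | methyl 2-[(E)-2-methoxy-4-[methoxy(methyl)amino]-4-oxobut-2-enyl]-4,6-dimethoxybenzoate | CON(C)C(=O)/C=C(/OC)Cc1cc(OC)cc(OC)c1C(=O)OC | intermediate
9 | 1-bromoheptane | CCCCCCCBr | starting material
10 | heptyllithium | [Li]CCCCCCC | intermediate
11 | 1-fluoro-3,5-dimethoxybenzene | COc1cc(F)cc(OC)c1 | starting material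
12 | 2-fluoro-4,6-dimethoxyphenyllithium | [Li]c1c(F)cc(OC)cc1OC | intermediate (not isolated)
13 | 3,5-dimethoxybenzyne | COC1=CC(OC)=CC#C1 | intermediate (not isolated)
14 | 2-heptyl-4,6-dimethoxyphenyllithium | [Li]c1c(CCCCCCC)cc(OC)cc1OC | intermediate (not isolated)
15 | (2-heptyl-4,6-dimethoxyphenyl)cerium dichloride | Cl[Ce](Cl)c1c(CCCCCCC)cc(OC)cc1OC | intermediate (not isolated)
16 | methyl 2-[(E)-4-(2-heptyl-4,6-dimethoxyphenyl)-2-methoxy-4-oxobut-2-enyl]-4,6-dimethoxybenzoate | CCCCCCCc1cc(OC)cc(OC)c1C(=O)/C=C(/OC)Cc1cc(OC)cc(OC)c1C(=O)OC | intermediate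
17 | methyl 2-[4-(2-heptyl-4,6-dihydroxyphenyl)-2,4-dioxobutyl]-4,6-dihydroxybenzoate | CCCCCCCc1cc(O)cc(O)c1C(=O)CC(=O)Cc1cc(O)cc(O)c1C(=O)OC | intermediate (not isolated)
18 | methyl 2-[(5-heptyl-7-hydroxy-4-oxo-4H-chromen-2-yl)methyl]-4,6-dihydroxybenzoate | CCCCCCCc1cc(O)cc2oc(Cc3cc(O)cc(O)c3C(=O)OC)cc(=O)c12 | intermediate
19 | siphulin | CCCCCCCc1cc(O)cc2oc(Cc3cc(O)cc(O)c3C(=O)O)cc(=O)c12 | target

Total step count: 8. Longest linear sequence: 7 steps (1, 2, 3, 4, 6, 7, 8). Step 5 is a one-step side branch that joins at step 6.

Steps most likely to fail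

Step 6.
- What may go wrong: proton transfer from the benzylic, vinylogously activated CH2 of 8 to the arylmetal, partial lithiation of 11 between the two methoxy groups (a position that cannot lose LiF), or consumption of 8 by unreacted heptyllithium.
- Fallback: the long electrophile is given up and the C2–C3 bond is made afterwards. This sets out from 10, 11 and 3 and comes back at 18.
- Aryllithium 14 is generated as in step 6 and captured with N-methoxy-N-methylacetamide, a small amide without activated protons, to give 1-(2-heptyl-4,6-dimethoxyphenyl)ethanone F1.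
- Acid 3 is converted with 1H-benzotriazole and SOCl2 in CH2Cl2 into methyl 2-[2-(benzotriazol-1-yl)-2-oxoethyl]-4,6-dimethoxybenzoate F2.
- Ketone F1 is then C-acylated with F2 under soft enolisation (MgBr2·OEt2, iPr2NEt, CH2Cl2, rt). These conditions are mild enough to avoid Claisen closure onto the ring C ester, and they give methyl 2-[4-(2-heptyl-4,6-dimethoxyphenyl)-2,4-dioxobutyl]-4,6-dimethoxybenzoate F3.
- Under the conditions of step 7, F3 passes through 17 and rejoins the route at 18.

Step 8.
- What may go wrong: incomplete dealkylation of the strongly chelated ester, or loss of CO2 from the liberated 2,4-dihydroxybenzoic acid during reaction or work-up.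
- Fallback: the carboxyl group is removed on purpose and put back last. This sets out from 18 and comes back at 19.
- Compound 18 is heated in 48% HBr/AcOH, conditions that chromones tolerate, so that ester cleavage and decarboxylation go to completion and give 2-(3,5-dihydroxybenzyl)-5-heptyl-7-hydroxy-4H-chromen-4-one F4.
- Ring C is now a symmetric 5-substituted resorcinol. It is carboxylated ortho to a hydroxyl and ortho to the CH2 group with MeOMgOCO2Me in DMF at 120 °C, the known carboxylation of 5-alkylresorcinols.
- The deactivated monophenolic ring A should not react, and cold acidic work-up gives 19.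

Step 7.
- What may go wrong: incomplete cleavage of the two non-chelated ethers, premature loss of the ester methyl group, or closure of the C2 carbonyl onto the ring C carboxyl instead of the ring A phenol at the open diketone stage.
- Fallback: ring closure and exhaustive demethylation are separated. This sets out from 16 and comes back at 18.
- BCl3 (3.5 equiv, CH2Cl2, −78 → 0 °C) cleaves only the chelation-activated methyl groups: C8a–OMe beside the ketone, the enol ether, and the ring C methoxy beside the ester.
- Brief treatment with catalytic HCl in MeOH then closes ring B to give methyl 2-[(5-heptyl-7-methoxy-4-oxo-4H-chromen-2-yl)methyl]-6-hydroxy-4-methoxybenzoate F5.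
- In F5 the C2 carbonyl is locked in the pyranone, and BBr3 (CH2Cl2, −78 °C → rt) removes the two remaining aryl methyl groups to give 18.

Further compounds
F1 | step 6 | 1-(2-heptyl-4,6-dimethoxyphenyl)ethanone | CCCCCCCc1cc(OC)cc(OC)c1C(C)=O
F2 | step 6 | methyl 2-[2-(benzotriazol-1-yl)-2-oxoethyl]-4,6-dimethoxybenzoate | COC(=O)c1c(OC)cc(OC)cc1CC(=O)n1nnc2ccccc12
F3 | step 6 | methyl 2-[4-(2-heptyl-4,6-dimethoxyphenyl)-2,4-dioxobutyl]-4,6-dimethoxybenzoate | CCCCCCCc1cc(OC)cc(OC)c1C(=O)CC(=O)Cc1cc(OC)cc(OC)c1C(=O)OC
F4 | step 8 | 2-(3,5-dihydroxybenzyl)-5-heptyl-7-hydroxy-4H-chromen-4-one | CCCCCCCc1cc(O)cc2oc(Cc3cc(O)cc(O)c3)cc(=O)c12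
F5 | step 7 | methyl 2-[(5-heptyl-7-methoxy-4-oxo-4H-chromen-2-yl)methyl]-6-hydroxy-4-methoxybenzoate | CCCCCCCc1cc(OC)cc2oc(Cc3cc(OC)cc(O)c3C(=O)OC)cc(=O)c12
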